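**Retrosynthetic overview**
- The target is the leuco (hydroquinone) form of a mixed 3,6-diacyloxy-2,5-diaryl-1,4-benzoquinone. Quinone reduction and O-debenzylation are done together in the last step, and the quinone fixes the para ester/ester and para OH/OH pattern.
- The mixed quinone diester comes from stepwise O-acylation of 4,4''-di-O-benzylatromentin: benzoyl first, then (R)-3-acetoxybutanoyl chloride made from (R)-3-hydroxybutanoic acid.
- Both aryl–aryl bonds are formed in one photochemical operation: twofold photoredox C–H arylation of 2,5-dihydroxy-1,4-benzoquinone with the diazonium salt generated from 4-(benzyloxy)aniline.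
- No ring is constructed: the central ring is bought as the quinone and the outer rings as the aniline. Order of events: aryl–aryl bonds, esters, reduction.

Assumption: the stereocentre in the given SMILES is read as (R), and the three starting materials are taken as catalogue chemicals.

**Route**

Step 1
Reactants: 1 2,5-dihydroxy-1,4-benzoquinone; 2 4-(benzyloxy)aniline
Product: 5 2,5-bis[4-(benzyloxy)phenyl]-3,6-dihydroxy-1,4-benzoquinone, via 4-(benzyloxy)benzenediazonium tetrafluoroborate 3 (not isolated), via 2-[4-(benzyloxy)phenyl]-3,6-dihydroxy-1,4-benzoquinone 4 (not isolated)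
Conditions: 2 (3.0 equiv), t-BuONO (3.0 equiv), HBF4 (50% aq, 4.0 equiv), MeCN, 0 °C, 30 min; then 1 (1.0 equiv), Ru(bpy)3Cl2·6H2O (2 mol%), MeCN/H2O 4:1, 450 nm LEDs, 20 °C, 16 h, Ar
Reagents that add atoms: none
Why: Proposed new method: a twofold visible-light photo-Meerwein C–H arylation of an unprotected 2,5-dihydroxy-para-benzoquinone, not yet shown on hydroxyquinones of this kind, in which the excited Ru(bpy)3 dication (divalent ruthenium) reduces 3 to the 4-(benzyloxy)phenyl radical and N2, the radical adds to the only C–H carbon of the quinone to give a captodatively stabilised α-hydroxy-α-acyl radical that is oxidised by trivalent ruthenium or by a further molecule of 3 (radical chain) and loses a proton to restore the hydroxyquinone, the sequence repeating at the second C–H via 4, while excess HBF4 keeps the acidic enol un-ionised and so suppresses azo coupling; the closest known reaction types are the photoredox Meerwein arylation of heteroarenes and enol derivatives with arenediazonium salts and the thermal diazonium arylation of quinones; no stereocentre is formed.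

Step 2
Reactants: 5 2,5-bis[4-(benzyloxy)phenyl]-3,6-dihydroxy-1,4-benzoquinone
Product: 6 3-(benzoyloxy)-6-hydroxy-2,5-bis[4-(benzyloxy)phenyl]-1,4-benzoquinone
Conditions: Et3N (2.2 equiv), BzCl (1.0 equiv, slow addition), CH2Cl2/THF, −78 → −20 °C; then cold 1 M HCl
Reagents that add atoms: benzoyl chloride O=C(Cl)c1ccccc1
Why: O-acylation of a vinylogous carboxylate with an acid chloride, in which the four oxygens of the dianion of 5 are equivalent and the dianion is more nucleophilic than the mono-benzoylated monoanion, so one equivalent of BzCl at low temperature stops mainly at the monoester, which settles as the para-quinone with OH para to OBz (recovered 5 and dibenzoate are recycled).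

Step 3
Reactants: 7 (R)-3-hydroxybutanoic acid
Product: 9 (R)-3-acetoxybutanoyl chloride, via (R)-3-acetoxybutanoic acid 8 (not isolated)
Conditions: AcCl (3 equiv), neat, 0 → 20 °C, 3 h, evaporate; then (COCl)2 (1.5 equiv), DMF (cat.), CH2Cl2, 0 → 20 °C, evaporate, bulb-to-bulb distillation
Reagents that add atoms: acetyl chloride CC(=O)Cl; oxalyl chloride O=C(Cl)C(=O)Cl
Why: O-acetylation of the secondary alcohol followed by DMF-catalysed (Vilsmeier-type) conversion of the acid into its chloride, with the purchased (R) centre carried through because no bond to it is broken.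

Step 4
Reactants: 6 3-(benzoyloxy)-6-hydroxy-2,5-bis[4-(benzyloxy)phenyl]-1,4-benzoquinone; 9 (R)-3-acetoxybutanoyl chloride
Product: 10 3-(benzoyloxy)-6-{[(3R)-3-acetoxybutanoyl]oxy}-2,5-bis[4-(benzyloxy)phenyl]-1,4-benzoquinone
Conditions: 9 (1.5 equiv), 2,6-lutidine (2.0 equiv), CH2Cl2, −30 → 0 °C, 1 h; cold 0.5 M HCl wash, rapid filtration through silica
Reagents that add atoms: none
Why: O-acylation of the acidic enol (vinylogous acid) by the acid chloride to give the vinylogous mixed anhydride, where the only free OH sits para to OBz and the enolate oxygen next to the ring carbonyl is the more charged and less hindered one, so the para-quinone diester forms, while the hindered weak base 2,6-lutidine avoids ketene formation, β-elimination of acetate and benzoyl scrambling, leaving the (R) centre untouched.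

Step 5
Reactants: 10 3-(benzoyloxy)-6-{[(3R)-3-acetoxybutanoyl]oxy}-2,5-bis[4-(benzyloxy)phenyl]-1,4-benzoquinone
Product: 11 2'-(benzoyloxy)-3',4,4'',6'-tetrahydroxy-[1,1':4',1''-terphenyl]-5'-yl (3R)-3-acetoxybutanoate
Conditions: H2 (1 atm), 10% Pd/C, EtOAc/THF 1:1, 20 °C, 6 h; filter under Ar
Reagents that add atoms: none
Why: Heterogeneous catalytic hydrogenation reduces the quinone to the hydroquinone (the two ring carbonyls become the two free OH groups para to each other) and hydrogenolyses both benzyl aryl ethers under neutral conditions that leave the two aryl esters, the acetate and the (R) centre unchanged and give no base to trigger ortho acyl migration.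

**Compound list**
1 | 2,5-dihydroxy-1,4-benzoquinone | O=C1C=C(O)C(=O)C=C1O | starting material
2 | 4-(benzyloxy)aniline | Nc1ccc(OCc2ccccc2)cc1 | starting material
3 | 4-(benzyloxy)benzenediazonium tetrafluoroborate | N#[N+]c1ccc(OCc2ccccc2)cc1.F[B-](F)(F)F | intermediate
4 | 2-[4-(benzyloxy)phenyl]-3,6-dihydroxy-1,4-benzoquinone | O=C1C=C(O)C(=O)C(c2ccc(OCc3ccccc3)cc2)=C1O | intermediate
5 | 2,5-bis[4-(benzyloxy)phenyl]-3,6-dihydroxy-1,4-benzoquinone (4,4''-di-O-benzylatromentin) | O=C1C(c2ccc(OCc3ccccc3)cc2)=C(O)C(=O)C(c2ccc(OCc3ccccc3)cc2)=C1O | intermediate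
6 | 3-(benzoyloxy)-6-hydroxy-2,5-bis[4-(benzyloxy)phenyl]-1,4-benzoquinone | O=C1C(c2ccc(OCc3ccccc3)cc2)=C(OC(=O)c2ccccc2)C(=O)C(c2ccc(OCc3ccccc3)cc2)=C1O | intermediate
7 | (R)-3-hydroxybutanoic acid | C[C@@H](O)CC(=O)O | starting material
8 | (R)-3-acetoxybutanoic acid | C[C@@H](OC(C)=O)CC(=O)O | intermediate
9 | (R)-3-acetoxybutanoyl chloride | C[C@@H](OC(C)=O)CC(=O)Cl | intermediate
10 | 3-(benzoyloxy)-6-{[(3R)-3-acetoxybutanoyl]oxy}-2,5-bis[4-(benzyloxy)phenyl]-1,4-benzoquinone | O=C1C(c2ccc(OCc3ccccc3)cc2)=C(OC(=O)c2ccccc2)C(=O)C(c2ccc(OCc3ccccc3)cc2)=C1OC(=O)C[C@@H](C)OC(C)=O | intermediate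
11 | 2'-(benzoyloxy)-3',4,4'',6'-tetrahydroxy-[1,1':4',1''-terphenyl]-5'-yl (3R)-3-acetoxybutanoate | CC(=O)O[C@H](C)CC(=O)Oc1c(O)c(-c2ccc(O)cc2)c(OC(=O)c2ccccc2)c(O)c1-c1ccc(O)cc1 | target

**Step count and risks**
Total steps: 5. Longest linear sequence: 4 (steps 1, 2, 4, 5).

The three steps most likely to fail:

Step 1 (the proposed new photochemical diarylation). Risks are azo coupling at the enol carbon, stalling at mono-aryl quinone 4, and quenching of the photocatalyst by the quinone. The fallback uses known chemistry, sets out from 1 and comes back at 5. Heating 1 in MeOH with HCl gives 2,5-dimethoxy-1,4-benzoquinone F1. Bromination with Br2 in AcOH gives 2,5-dibromo-3,6-dimethoxy-1,4-benzoquinone F2. Twofold Suzuki–Miyaura coupling of F2 with commercial [4-(benzyloxy)phenyl]boronic acid (Pd(PPh3)4, K2CO3, dioxane/H2O, 80 °C) gives 2,5-bis[4-(benzyloxy)phenyl]-3,6-dimethoxy-1,4-benzoquinone F3. NaOH in dioxane/H2O followed by HCl hydrolyses both vinylogous methyl esters and delivers 5.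

Step 2 (mono-benzoylation). The risk is a near-statistical mixture of 5, 6 and dibenzoate, or acyl exchange between molecules. The fallback sets out from 5 and comes back at 6 by over-acylation and selective mono-cleavage. Excess BzCl in pyridine/CH2Cl2 gives 3,6-bis(benzoyloxy)-2,5-bis[4-(benzyloxy)phenyl]-1,4-benzoquinone F4. Then LiOH (1.0 equiv) in THF/H2O at 0 °C cleaves one benzoate only, as in the selective monohydrolysis of symmetric diesters, because the enolate formed after the first cleavage deactivates the second ester. Acidification gives 6.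

Step 4 (second acylation). The risks are a sluggish reaction of the deactivated, hindered enol of 6 with a β-acetoxy acid chloride that can eliminate to the crotonate, and benzoyl scrambling. The fallback sets out from 5 and comes back at 10 by reversing the order of the two acylations. The fragile chloride 9 (1.0 equiv, 2,6-lutidine, CH2Cl2, −40 °C) is coupled first to the more reactive unacylated hydroxyquinone to give 3-{[(3R)-3-acetoxybutanoyl]oxy}-6-hydroxy-2,5-bis[4-(benzyloxy)phenyl]-1,4-benzoquinone F5. The robust, non-enolisable BzCl (2,6-lutidine, CH2Cl2, −20 °C) is then used for the harder second acylation, which gives 10.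

**Further compounds**
F1 | step 1 | 2,5-dimethoxy-1,4-benzoquinone | COC1=CC(=O)C(OC)=CC1=O
F2 | step 1 | 2,5-dibromo-3,6-dimethoxy-1,4-benzoquinone | COC1=C(Br)C(=O)C(OC)=C(Br)C1=O
F3 | step 1 | 2,5-bis[4-(benzyloxy)phenyl]-3,6-dimethoxy-1,4-benzoquinone | COC1=C(c2ccc(OCc3ccccc3)cc2)C(=O)C(OC)=C(c2ccc(OCc3ccccc3)cc2)C1=O
F4 | step 2 | 3,6-bis(benzoyloxy)-2,5-bis[4-(benzyloxy)phenyl]-1,4-benzoquinone | O=C1C(c2ccc(OCc3ccccc3)cc2)=C(OC(=O)c2ccccc2)C(=O)C(c2ccc(OCc3ccccc3)cc2)=C1OC(=O)c1ccccc1
F5 | step 4 | 3-{[(3R)-3-acetoxybutanoyl]oxy}-6-hydroxy-2,5-bis[4-(benzyloxy)phenyl]-1,4-benzoquinone | O=C1C(c2ccc(OCc3ccccc3)cc2)=C(O)C(=O)C(c2ccc(OCc3ccccc3)cc2)=C1OC(=O)C[C@@H](C)OC(C)=O
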